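**Plan**

1. Cuts (retrosynthesis): in ring B (the spiro cyclohexane) the C–OH bond of its C(Me)(OH) carbon (back to an exocyclic methylene) and both bonds from the spiro carbon to the ring B methylenes (one to a π-allyl unit, one to an aldehyde carbon); in ring C (the cyclopentane) the bond between the C(Me)(OH) carbon and the ring-fusion CH that carries the CH2 branch.
2. Enabling feature: ring C has C(Me)(OH) next to a CH with a one-carbon branch (a 3-hydroxy aldehyde pattern) and a three-carbon branch on the next CH. That is a 1-methyl-4-isopropenylcyclohexane with one ring carbon pushed out into the branch, i.e. the product of a 1,2-shift of the carbinol carbon in a cyclohexane 2-oxy-3-sulfonate.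
3. Forward: (1R,4R)-p-mentha-2,8-dien-1-ol → all-cis triol → 3-tosylate, 2-ketone, silyl ether, allylic chloride → hydride-triggered ring contraction gives ring C → reductive alkylation of the gem-diprenyl acylphloroglucinol (ring A, one step) → palladium π-allyl spirocyclisation closes ring B → Markovnikov hydration of the methylidene.
4. Stereochemistry: the ring C carbinol and the branch-bearing CH come from the terpene (the carbinol carbon migrates with retention); the other ring-fusion CH is set by inversion in the 1,2-shift, the sulfonate having been placed by a directed dihydroxylation; the spiro carbon by the chiral palladium ligand; the ring B carbinol by equatorial capture of O2.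

Key step: step 7

Assumption: (1R,4R)-p-mentha-2,8-dien-1-ol (the trans isomer, the main tertiary alcohol from dye-sensitised photo-oxygenation of (R)-limonene and reduction) is taken as purchasable.
Remark: the acylphloroglucinol intermediates are drawn as one enol tautomer. In steps 2–7 the cyclohexane atoms are numbered C1 (the C(Me)(O) carbon), C2, C3 and C4 (the CH bearing the propenyl branch).

**Step 1**
Reactants: 1 2',4',6'-trihydroxyacetophenone; 2 prenyl bromide (2.1 equiv)
Product: 3 2-acetyl-3,5-dihydroxy-4,4-bis(3-methylbut-2-en-1-yl)cyclohexa-2,5-dien-1-one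
Conditions: NaOMe (3 equiv), MeOH, 0 °C to rt; chromatography
Reagents that add atoms: none
Why: Dearomative double C-prenylation of the phloroglucinol polyanion in a protic medium should put the second prenyl group on the already alkylated ring carbon to give the geminal pair, which is separated from the mono- and 3,5-diprenyl isomers.

**Step 2**
Reactants: 4 (1R,4R)-p-mentha-2,8-dien-1-ol
Product: 5 (1R,2S,3S,4S)-1-methyl-4-(prop-1-en-2-yl)cyclohexane-1,2,3-triol
Conditions: OsO4 (1.05 equiv), TMEDA (1.1 equiv), CH2Cl2, −78 °C; then aq. Na2SO3, THF, reflux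
Reagents that add atoms: osmium tetroxide O=[Os](=O)(=O)=O
Why: Hydroxyl-directed syn-dihydroxylation: the hydrogen-bonded OsO4·TMEDA complex should add to the ring alkene on the face of the tertiary OH (also the face away from the pseudo-axial methyl), giving the all-cis triol and leaving the isopropenyl group untouched.

**Step 3**
Reactants: 5
Product: 6 (1S,2S,3R,6S)-2,3-dihydroxy-3-methyl-6-(prop-1-en-2-yl)cyclohexyl 4-methylbenzenesulfonate
Conditions: Bu2SnO (5 mol %), TsCl (1.05 equiv), Et3N, CH2Cl2, rt
Reagents that add atoms: p-toluenesulfonyl chloride Cc1ccc(cc1)S(Cl)(=O)=O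
Why: Tin-acetal-mediated regioselective sulfonylation of a cis-1,2-diol should take the equatorial secondary oxygen at C3 and leave the axial C2 hydroxyl (next to the quaternary carbon) and the tertiary hydroxyl free.

**Step 4**
Reactants: 6
Product: 7 (1S,3R,6S)-3-hydroxy-3-methyl-2-oxo-6-(prop-1-en-2-yl)cyclohexyl 4-methylbenzenesulfonate
Conditions: IBX, DMSO, rt
Reagents that add atoms: none
Why: IBX oxidises the secondary carbinol of a secondary/tertiary 1,2-diol to the α-ketol without glycol cleavage, and the neutral medium should keep the sulfonate-bearing centre intact.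

**Step 5**
Reactants: 7
Product: 8 (1S,3R,6S)-3-methyl-2-oxo-6-(prop-1-en-2-yl)-3-(triethylsilyloxy)cyclohexyl 4-methylbenzenesulfonate
Conditions: Et3SiOTf (1.2 equiv), 2,6-lutidine, CH2Cl2, −78 to 0 °C
Reagents that add atoms: triethylsilyl triflate CC[Si](CC)(CC)OS(=O)(=O)C(F)(F)F
Why: Silylation of the only hydroxyl; the cap keeps the tertiary oxygen from acting as an alkoxide (Grob-type fragmentation) in step 7 and protects the later 3-oxy aldehyde.

**Step 6**
Reactants: 8
Product: 9 (1S,3R,6S)-6-(3-chloroprop-1-en-2-yl)-3-methyl-2-oxo-3-(triethylsilyloxy)cyclohexyl 4-methylbenzenesulfonate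
Conditions: Ca(OCl)2, CO2 (solid), CH2Cl2/H2O, 0 °C
Reagents that add atoms: calcium hypochlorite [Ca+2].[O-]Cl.[O-]Cl
Why: Ene-type allylic chlorination of the isopropenyl group by HOCl (chlorine to the terminal CH2, proton lost from the methyl group) should give the 2-(chloromethyl)allyl unit while ketone, sulfonate and silyl ether stay inert.

**Step 7**
Reactants: 9
Product: 11 (1S,2R,5R)-5-(3-chloroprop-1-en-2-yl)-2-methyl-2-(triethylsilyloxy)cyclopentane-1-carbaldehyde, via aluminium alkoxide 10 (not isolated)
Conditions: i-Bu2AlH (1.1 equiv), CH2Cl2, −78 °C; then Et3Al (2 equiv), −78 to −20 °C; aq. potassium sodium tartrate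
Reagents that add atoms: none
Why: i-Bu2AlH adds hydride to the C2 ketone; in alkoxide 10 the ring bond C1–C2 is anti-periplanar to the equatorial C3–OTs bond, so the silyloxy-bearing carbon C1 shifts from C2 to C3 as the aluminium-activated sulfonate leaves and C2 becomes the aldehyde carbon, contracting the cyclohexane to the cyclopentane. The closest known reaction type is the aluminium-promoted reductive pinacol-type 1,2-shift of α-sulfonyloxy ketones, together with the alkoxide-driven ring contraction of cis-2-sulfonyloxycyclohexanols to cyclopentanecarbaldehydes. The five-membered ring closes by a suprafacial 1,2-alkyl shift, the migrating carbon displacing the sulfonate from the rear of C3. The new CH(CHO) centre is set by that inversion (a sulfonate trans to the allyl branch gives the aldehyde trans to it, which is also the more stable epimer), the migrating C(Me)(OSiEt3) centre keeps its configuration and the allyl-bearing centre is not touched. The step needs migration of C1 instead of hydride shift, epoxide closure, fragmentation or silyl transfer: the equatorial sulfonate (chair fixed by the equatorial allyl branch and the two 1,3-cis oxygens) leaves only that ring bond aligned, the silyl cap blocks the tertiary alkoxide, and the covalent aluminium alkoxide does not relay the silyl group.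

**Step 8**
Reactants: 11; 3
Product: 14 2-acetyl-6-{[(1S,2R,5R)-5-(3-chloroprop-1-en-2-yl)-2-hydroxy-2-methylcyclopentyl]methyl}-3,5-dihydroxy-4,4-bis(3-methylbut-2-en-1-yl)cyclohexa-2,5-dien-1-one, via alkylidene trione 12 (not isolated), via silyl ether 13 (not isolated)
Conditions: L-proline (20 mol %), diethyl 2,6-dimethyl-1,4-dihydropyridine-3,5-dicarboxylate (1.2 equiv), CH2Cl2, rt; then HF·pyridine, THF, 0 °C
Reagents that add atoms: none
Why: Organocatalytic reductive alkylation (Knoevenagel condensation at the free ring carbon of 3, then conjugate hydride transfer from the Hantzsch ester before the alkylidene can isomerise or add a second trione); the silyl ether, no longer needed, is cleaved in the same pot and no stereocentre is formed.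

**Step 9**
Reactants: 14
Product: 15 spiro triketone with a methylidene group in ring B (spiro carbon S; ring fusion trans; ring C carbinol R)
Conditions: Pd2(dba)3·CHCl3 (2.5 mol %), DACH-phenyl bisphosphine ligand [N,N'-trans-cyclohexane-1,2-diylbis(2-diphenylphosphinobenzamide)] (7.5 mol %, enantiomer matched to the required spiro configuration), Et3N (2.2 equiv), CH2Cl2, 0 °C
Reagents that add atoms: none
Why: Intramolecular Tsuji–Trost allylic alkylation: zerovalent palladium ionises the allylic chloride to a 2-substituted π-allyl with equivalent termini, and the enolate carbon between the two ring A carbonyls attacks one terminus to close ring B (C-alkylation, since O-alkylation would need an eight-membered ring). The chiral ligand pocket is the element meant to choose the enolate face and so the spiro configuration, because the substrate's two flanking carbonyls offer little bias; the ligand enantiomer is the one that gives 15 as drawn, and the weak amine base keeps uncatalysed closure slow.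

**Step 10**
Reactants: 15
Product: 17 CNP0266834.1 (target), via hydroperoxide 16 (not isolated)
Conditions: Mn(dpm)3 (10 mol %), PhSiH3, O2 (1 atm), i-PrOH/CH2Cl2, 0 °C; then PPh3
Reagents that add atoms: dioxygen O=O
Why: Mukaiyama hydration by metal-hydride hydrogen-atom transfer: the hydrogen atom should go to the exocyclic CH2 (a 1,1-disubstituted alkene reacts ahead of the two trisubstituted prenyl alkenes), and the tertiary ring B radical should be trapped by O2 from the equatorial side, the axial side being screened by the syn-axial carbonyl on the spiro carbon and the axial ring-fusion hydrogen, which gives equatorial OH and axial methyl as in the target; PPh3 reduces the hydroperoxide.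

**Compound list**

1 | 2',4',6'-trihydroxyacetophenone | CC(=O)c1c(O)cc(O)cc1O | starting material
2 | prenyl bromide (1-bromo-3-methylbut-2-ene) | CC(C)=CCBr | starting material
3 | 2-acetyl-3,5-dihydroxy-4,4-bis(3-methylbut-2-en-1-yl)cyclohexa-2,5-dien-1-one (enol form of the gem-diprenyl trione) | CC(=O)C1=C(O)C(CC=C(C)C)(CC=C(C)C)C(O)=CC1=O | intermediate
4 | (1R,4R)-1-methyl-4-(prop-1-en-2-yl)cyclohex-2-en-1-ol (trans-p-mentha-2,8-dien-1-ol) | C[C@]1(O)C=C[C@H](C(C)=C)CC1 | starting material
5 | (1R,2S,3S,4S)-1-methyl-4-(prop-1-en-2-yl)cyclohexane-1,2,3-triol (three hydroxyls cis, all trans to the propenyl group) | C[C@]1(O)[C@@H](O)[C@@H](O)[C@H](C(C)=C)CC1 | intermediate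
6 | (1S,2S,3R,6S)-2,3-dihydroxy-3-methyl-6-(prop-1-en-2-yl)cyclohexyl 4-methylbenzenesulfonate | C[C@]1(O)[C@@H](O)[C@@H](OS(=O)(=O)c2ccc(C)cc2)[C@H](C(C)=C)CC1 | intermediate
7 | (1S,3R,6S)-3-hydroxy-3-methyl-2-oxo-6-(prop-1-en-2-yl)cyclohexyl 4-methylbenzenesulfonate | C[C@]1(O)C(=O)[C@@H](OS(=O)(=O)c2ccc(C)cc2)[C@H](C(C)=C)CC1 | intermediate
8 | (1S,3R,6S)-3-methyl-2-oxo-6-(prop-1-en-2-yl)-3-(triethylsilyloxy)cyclohexyl 4-methylbenzenesulfonate | C[C@]1(O[Si](CC)(CC)CC)C(=O)[C@@H](OS(=O)(=O)c2ccc(C)cc2)[C@H](C(C)=C)CC1 | intermediate
9 | (1S,3R,6S)-6-(3-chloroprop-1-en-2-yl)-3-methyl-2-oxo-3-(triethylsilyloxy)cyclohexyl 4-methylbenzenesulfonate | C[C@]1(O[Si](CC)(CC)CC)C(=O)[C@@H](OS(=O)(=O)c2ccc(C)cc2)[C@H](C(CCl)=C)CC1 | intermediate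
10 | diisobutylaluminium alkoxide of the C2 carbinol from 9 (drawn as the cis alkoxide; the C2 epimer would shift alike) | C[C@]1(O[Si](CC)(CC)CC)[C@@H](O[Al](CC(C)C)CC(C)C)[C@@H](OS(=O)(=O)c2ccc(C)cc2)[C@H](C(CCl)=C)CC1 | intermediate
11 | (1S,2R,5R)-5-(3-chloroprop-1-en-2-yl)-2-methyl-2-(triethylsilyloxy)cyclopentane-1-carbaldehyde (CHO cis to OSiEt3, trans to the allyl branch) | O=C[C@H]1[C@H](C(CCl)=C)CC[C@@]1(C)O[Si](CC)(CC)CC | intermediate
12 | Knoevenagel adduct of 3 and 11 (alkylidene trione; alkene geometry not fixed, it is reduced at once) | CC(=O)C1=C(O)C(CC=C(C)C)(CC=C(C)C)C(=O)C(=C[C@H]2[C@H](C(CCl)=C)CC[C@@]2(C)O[Si](CC)(CC)CC)C1=O | intermediate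
13 | triethylsilyl ether of 14 | CC(=O)C1=C(O)C(CC=C(C)C)(CC=C(C)C)C(O)=C(C[C@H]2[C@H](C(CCl)=C)CC[C@@]2(C)O[Si](CC)(CC)CC)C1=O | intermediate
14 | 2-acetyl-6-{[(1S,2R,5R)-5-(3-chloroprop-1-en-2-yl)-2-hydroxy-2-methylcyclopentyl]methyl}-3,5-dihydroxy-4,4-bis(3-methylbut-2-en-1-yl)cyclohexa-2,5-dien-1-one | CC(=O)C1=C(O)C(CC=C(C)C)(CC=C(C)C)C(O)=C(C[C@H]2[C@H](C(CCl)=C)CC[C@@]2(C)O)C1=O | intermediate
15 | spiro triketone: target skeleton with an exocyclic methylene in place of the ring B C(Me)(OH) | CC(=O)C1=C(O)C(CC=C(C)C)(CC=C(C)C)C(=O)[C@@]2(C[C@H]3[C@@H](CC[C@@]3(C)O)C(=C)C2)C1=O | intermediate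
16 | tertiary hydroperoxide of the target (OOH in place of the ring B OH) | CC(=O)C1=C(O)C(CC=C(C)C)(CC=C(C)C)C(=O)[C@@]2(C[C@H]3[C@@H](CC[C@@]3(C)O)[C@](C)(OO)C2)C1=O | intermediate
17 | CNP0266834.1 (spiro carbon S; ring-fusion CH next to the ring C carbinol S, other ring-fusion CH R; both carbinol carbons R) | CC(=O)C1=C(O)C(CC=C(C)C)(CC=C(C)C)C(=O)[C@@]2(C[C@H]3[C@@H](CC[C@@]3(C)O)[C@](C)(O)C2)C1=O | target

**Step count and risks**

Total steps: 10. Longest linear sequence: 9 steps (steps 2–10, from 4); step 1 is a one-step branch.

Steps most likely to fail: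

Step 9. The ligand may not discriminate the two enolate faces well enough, since the two carbonyl flanks of the spiro carbon are sterically alike, and uncatalysed closure may erode the control, so the spiro epimer may form alongside. The fallback closes ring B through the other bond and also bypasses step 8. It sets out from 11: NaBH4 in MeOH should give the primary alcohol F1, and TsCl in pyridine its tosylate F2. Pd(PPh3)4 with Cs2CO3 in THF should join F2 and 3 by intermolecular C-allylation to the open-chain allylated trione F3. Cs2CO3 and NaI in DMF, if needed with a chiral quaternary ammonium phase-transfer catalyst, should then close the ring by 6-exo-tet C-alkylation at the sulfonate carbon to the silylated spiro triketone F4. HF·pyridine returns the route to 15. The enolate is then held by the allyl tether in an SN2 transition state, which gives a different intrinsic bias, and the epimers are separable at F4.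

Step 10. Hydrogen-atom transfer may reach a prenyl alkene, O2 capture may lack facial selectivity, and the β-triketone may sequester the manganese. The fallback is ionic: oxymercuration of 15 with Hg(OAc)2 in THF/H2O, which takes 1,1-disubstituted alkenes well ahead of trisubstituted ones and should open the mercurinium ion at the tertiary carbon from the equatorial side, to the organomercurial F5. NaBH4 in aqueous NaOH at 0 °C then gives 17 directly.

Step 7. The aluminium alkyls may add to or reduce the aldehyde, or the Lewis acid may ionise the sulfonate before the alkoxide pushes, opening hydride-shift and elimination paths. The fallback triggers the same ring contraction with an oxygen nucleophile. It sets out from 8: NaOMe in MeOH at 0 °C should add to the ketone and drive a semibenzilic (quasi-Favorskii) shift of the same carbon to the methyl ester F6, which can equilibrate to the needed trans ester under these conditions. Ene-chlorination with Ca(OCl)2/CO2 gives the chloro ester F7, and i-Bu2AlH (1 equiv, CH2Cl2, −78 °C) returns the route to 11.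

**Further compounds**

F1 | step 9 | [(1R,2R,5R)-5-(3-chloroprop-1-en-2-yl)-2-methyl-2-(triethylsilyloxy)cyclopentyl]methanol | OC[C@H]1[C@H](C(CCl)=C)CC[C@@]1(C)O[Si](CC)(CC)CC
F2 | step 9 | [(1R,2R,5R)-5-(3-chloroprop-1-en-2-yl)-2-methyl-2-(triethylsilyloxy)cyclopentyl]methyl 4-methylbenzenesulfonate | Cc1ccc(cc1)S(=O)(=O)OC[C@H]2[C@H](C(CCl)=C)CC[C@@]2(C)O[Si](CC)(CC)CC
F3 | step 9 | open-chain C-allylated trione bearing the primary tosylate (enol form) | CC(=O)C1=C(O)C(CC=C(C)C)(CC=C(C)C)C(O)=C(CC(=C)[C@@H]2CC[C@@](C)(O[Si](CC)(CC)CC)[C@H]2COS(=O)(=O)c3ccc(C)cc3)C1=O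
F4 | step 9 | triethylsilyl ether of 15 | CC(=O)C1=C(O)C(CC=C(C)C)(CC=C(C)C)C(=O)[C@@]2(C[C@H]3[C@@H](CC[C@@]3(C)O[Si](CC)(CC)CC)C(=C)C2)C1=O
F5 | step 10 | acetoxymercurio-methyl carbinol from 15 (CH2HgOAc in place of the ring B methyl of the target) | CC(=O)C1=C(O)C(CC=C(C)C)(CC=C(C)C)C(=O)[C@@]2(C[C@H]3[C@@H](CC[C@@]3(C)O)[C@](C[Hg]OC(C)=O)(O)C2)C1=O
F6 | step 7 | methyl (1S,2R,5R)-2-methyl-5-(prop-1-en-2-yl)-2-(triethylsilyloxy)cyclopentane-1-carboxylate | COC(=O)[C@H]1[C@H](C(C)=C)CC[C@@]1(C)O[Si](CC)(CC)CC
F7 | step 7 | methyl (1S,2R,5R)-5-(3-chloroprop-1-en-2-yl)-2-methyl-2-(triethylsilyloxy)cyclopentane-1-carboxylate | COC(=O)[C@H]1[C@H](C(CCl)=C)CC[C@@]1(C)O[Si](CC)(CC)CC
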